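**Strategy.** The quinone ring (C1–C4, C4a, C8a) carries a vicinal oxygenated pair, C1 (carbonyl) and C2 (methoxy-bearing). This C1–C2 edge is read as an oxalate. The rest, C3–C4–C4a–C8a, is read as an acetophenone acting as a 1,4-dinucleophile: enolate carbon at C3, lithiated ring carbon at C8a. The key step treats the C,O-dimetalated bromo ketone, which already holds the methoxy group at C6 and the 3,4-dimethoxyphenyl group at C8, with dimethyl oxalate. Aryllithium acylation joins C8a to C1, a Claisen closure joins C3 to C2, and the 2-hydroxy-1,4-naphthoquinone results in one operation. The position of the bromine decides for C8a against C5. O-Methylation completes the target.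

Key step: step 4

Remark: the target is achiral, so no stereocentre has to be set; atom numbers are those of naphthalene-1,4-dione (C1 and C4 carbonyl carbons, C2 and C6 methoxy-bearing, C8 aryl-bearing).

Step 1
Reactants: 1 1-(2-amino-5-methoxyphenyl)ethanone
Product: 2 1-(2-amino-3-iodo-5-methoxyphenyl)ethanone
Conditions: NIS (1.05 equiv), AcOH, rt
Reagents that add atoms: N-iodosuccinimide, O=C1CCC(=O)N1I
Why: Electrophilic aromatic iodination should go to the free position ortho to the amino group (its para position is blocked by the methoxy group), which is also meta to the acetyl group, whereas the two positions ortho to the methoxy group are deactivated by the acetyl group.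

Step 2
Reactants: 2 1-(2-amino-3-iodo-5-methoxyphenyl)ethanone
Product: 4 1-(2-bromo-3-iodo-5-methoxyphenyl)ethanone, via diazonium bromide 3 (not isolated)
Conditions: NaNO2, 48% aq. HBr, MeCN, 0 °C; CuBr (0.2 equiv), 0 to 60 °C
Reagents that add atoms: hydrogen bromide, Br
Why: Sandmeyer bromination: diazotisation gives the arenediazonium bromide, and electron transfer from CuBr releases N2 and passes bromide to the aryl radical, which puts bromine on the carbon that becomes C8a and leaves the C–I bond in place.

Step 3
Reactants: 4 1-(2-bromo-3-iodo-5-methoxyphenyl)ethanone; 5 (3,4-dimethoxyphenyl)boronic acid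
Product: 6 1-[2-bromo-3-(3,4-dimethoxyphenyl)-5-methoxyphenyl]ethanone
Conditions: Pd(PPh3)4 (5 mol %), Na2CO3, DME/H2O, 80 °C
Reagents that add atoms: none
Why: Suzuki–Miyaura coupling: zerovalent palladium inserts into the C–I bond far faster than into the C–Br bond, and after the coupling the bromide lies between two ortho substituents and should stay untouched.

Step 4
Reactants: 6 1-[2-bromo-3-(3,4-dimethoxyphenyl)-5-methoxyphenyl]ethanone; 7 dimethyl oxalate
Product: 12 8-(3,4-dimethoxyphenyl)-2-hydroxy-6-methoxynaphthalene-1,4-dione, via potassium enolate 8 (not isolated), via C-lithiated potassium enolate 9 (not isolated), via keto ester enolate 10 (not isolated), via potassium quinonolate 11 (not isolated)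
Conditions: KH (1.1 equiv), THF, 0 °C; t-BuLi (2.1 equiv), −78 °C; 7 (1.1 equiv), −78 °C to rt; aq. HCl
Reagents that add atoms: none
Why: KH turns the ketone into its potassium enolate, which shields the carbonyl group and arms C3, and t-BuLi then exchanges the bromine at C8a for lithium to give a C,O-dimetalated 1,4-dinucleophile; the aryllithium adds to one ester group of dimethyl oxalate (C8a–C1, aryl glyoxylate formation) and the enolate carbon C3 attacks the second ester carbon C2 with loss of methoxide (Claisen condensation), and the opposite order of the two acylations leads to the same ring. The closest known reaction type is the annulation of ortho-lithiated dianions with dialkyl oxalates, as in the isatin synthesis from ortho-lithiated N-acyl anilides, here ended by a Dieckmann-type Claisen closure in place of N-acylation. The only ring closed is the quinone ring, by a 6-(enolendo)-exo-trig attack of C3 on the ester carbonyl C2. No stereocentre is formed. The step needs C8a and not C5 to react, which the position of the bromine fixes, and it needs C-acylation over O-acylation and over the reversible aldol attack of C3 on the C1 ketone, which the irreversible deprotonation of the 1,2,4-trione to the stabilised salt 11 should secure.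

Step 5
Reactants: 12 8-(3,4-dimethoxyphenyl)-2-hydroxy-6-methoxynaphthalene-1,4-dione
Product: 13 8-(3,4-dimethoxyphenyl)-2,6-dimethoxynaphthalene-1,4-dione
Conditions: MeOH, conc. HCl (cat.), reflux
Reagents that add atoms: methanol, CO
Why: Acid-catalysed vinylogous Fischer esterification (addition of methanol at C2 of the protonated hydroxyquinone and loss of water) is the standard way from 2-hydroxy-1,4-naphthoquinones to their 2-methyl ethers, and the aryl methyl ethers are inert to it.

**Compound list**

1 | 1-(2-amino-5-methoxyphenyl)ethanone | CC(=O)c1cc(OC)ccc1N | starting material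
2 | 1-(2-amino-3-iodo-5-methoxyphenyl)ethanone | CC(=O)c1cc(OC)cc(I)c1N | intermediate
3 | 2-acetyl-6-iodo-4-methoxybenzenediazonium bromide (formed in the flask) | CC(=O)c1cc(OC)cc(I)c1[N+]#N.[Br-] | intermediate
4 | 1-(2-bromo-3-iodo-5-methoxyphenyl)ethanone | CC(=O)c1cc(OC)cc(I)c1Br | intermediate
5 | (3,4-dimethoxyphenyl)boronic acid | COc1ccc(B(O)O)cc1OC | starting material
6 | 1-[2-bromo-3-(3,4-dimethoxyphenyl)-5-methoxyphenyl]ethanone | CC(=O)c1cc(OC)cc(-c2ccc(OC)c(OC)c2)c1Br | intermediate
7 | dimethyl oxalate | COC(=O)C(=O)OC | starting material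
8 | potassium 1-[2-bromo-3-(3,4-dimethoxyphenyl)-5-methoxyphenyl]ethenolate (formed in the flask) | [K]OC(=C)c1cc(OC)cc(-c2ccc(OC)c(OC)c2)c1Br | intermediate
9 | potassium 1-[3-(3,4-dimethoxyphenyl)-2-lithio-5-methoxyphenyl]ethenolate (formed in the flask) | [Li]c1c(C(=C)O[K])cc(OC)cc1-c1ccc(OC)c(OC)c1 | intermediate
10 | potassium enolate of methyl 2-[2-acetyl-6-(3,4-dimethoxyphenyl)-4-methoxyphenyl]-2-oxoacetate (formed in the flask) | COC(=O)C(=O)c1c(C(=C)O[K])cc(OC)cc1-c1ccc(OC)c(OC)c1 | intermediate
11 | potassium 8-(3,4-dimethoxyphenyl)-6-methoxy-1,4-dioxo-1,4-dihydronaphthalen-2-olate (formed in the flask) | [K]OC1=CC(=O)c2cc(OC)cc(-c3ccc(OC)c(OC)c3)c2C1=O | intermediate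
12 | 8-(3,4-dimethoxyphenyl)-2-hydroxy-6-methoxynaphthalene-1,4-dione | OC1=CC(=O)c2cc(OC)cc(-c3ccc(OC)c(OC)c3)c2C1=O | intermediate
13 | 8-(3,4-dimethoxyphenyl)-2,6-dimethoxynaphthalene-1,4-dione | COC1=CC(=O)c2cc(OC)cc(-c3ccc(OC)c(OC)c3)c2C1=O | target

Total step count: 5
Longest linear sequence: 5 steps (1 to 13); 5 and 7 are bought.

**Steps most likely to fail**

1. Step 4 (key step). What may go wrong: incomplete bromine–lithium exchange or proton quench of the hindered aryllithium before it is acylated; metalation of the methoxy-bearing rings by the mixed lithium/potassium base; one oxalate taking up two dianions; O-acylation of the enolate in place of the Claisen closure. Fallback (stepwise, ketone masked): from 6, ketalisation (ethylene glycol, TsOH, toluene, Dean–Stark) would give 2-[2-bromo-3-(3,4-dimethoxyphenyl)-5-methoxyphenyl]-2-methyl-1,3-dioxolane F1. Bromine–lithium exchange (t-BuLi, THF, −78 °C) would give [2-(3,4-dimethoxyphenyl)-4-methoxy-6-(2-methyl-1,3-dioxolan-2-yl)phenyl]lithium F2, which is added to an excess of 7 to give methyl 2-[2-(3,4-dimethoxyphenyl)-4-methoxy-6-(2-methyl-1,3-dioxolan-2-yl)phenyl]-2-oxoacetate F3. Aqueous HCl in THF would remove the ketal to give methyl 2-[2-acetyl-6-(3,4-dimethoxyphenyl)-4-methoxyphenyl]-2-oxoacetate F4. KOt-Bu in THF should then close the ring by a Dieckmann-type Claisen condensation and return to the route at 11, which aqueous HCl turns into 12.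

2. Step 2. What may go wrong: slow diazotisation of the weakly basic, doubly ortho-substituted amine; ring closure of the diazonium ion onto the enol of the neighbouring acetyl group; exchange of the ortho iodide by bromide. Fallback (coupling before the amine is replaced): from 2, Suzuki–Miyaura coupling with 5 (Pd(PPh3)4, Na2CO3, DME/H2O, 80 °C) would give 1-[2-amino-3-(3,4-dimethoxyphenyl)-5-methoxyphenyl]ethanone F5. Aprotic diazotisation in the presence of the bromide donor (t-BuONO, CuBr2, MeCN, 0 °C to rt) would pass through 2-acetyl-6-(3,4-dimethoxyphenyl)-4-methoxybenzenediazonium bromide F6, which is consumed as it forms, and rejoin the route at 6; compound 4 is bypassed.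

3. Step 5. What may go wrong: the addition of methanol may stall short of full conversion or deliver the isomeric 4-methoxy-1,2-quinone. Fallback (C2 made electrophilic): from 12, SOCl2 with catalytic DMF at reflux would give 2-chloro-8-(3,4-dimethoxyphenyl)-6-methoxynaphthalene-1,4-dione F7, and NaOMe in MeOH at 0 °C should replace the chloride by addition–elimination at C2 to give 13.

**Further compounds**

F1 | step 4 | 2-[2-bromo-3-(3,4-dimethoxyphenyl)-5-methoxyphenyl]-2-methyl-1,3-dioxolane | CC1(OCCO1)c1cc(OC)cc(-c2ccc(OC)c(OC)c2)c1Br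
F2 | step 4 | [2-(3,4-dimethoxyphenyl)-4-methoxy-6-(2-methyl-1,3-dioxolan-2-yl)phenyl]lithium | [Li]c1c(cc(OC)cc1-c1ccc(OC)c(OC)c1)C1(C)OCCO1
F3 | step 4 | methyl 2-[2-(3,4-dimethoxyphenyl)-4-methoxy-6-(2-methyl-1,3-dioxolan-2-yl)phenyl]-2-oxoacetate | COC(=O)C(=O)c1c(cc(OC)cc1-c1ccc(OC)c(OC)c1)C1(C)OCCO1
F4 | step 4 | methyl 2-[2-acetyl-6-(3,4-dimethoxyphenyl)-4-methoxyphenyl]-2-oxoacetate | COC(=O)C(=O)c1c(C(C)=O)cc(OC)cc1-c1ccc(OC)c(OC)c1
F5 | step 2 | 1-[2-amino-3-(3,4-dimethoxyphenyl)-5-methoxyphenyl]ethanone | CC(=O)c1cc(OC)cc(-c2ccc(OC)c(OC)c2)c1N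
F6 | step 2 | 2-acetyl-6-(3,4-dimethoxyphenyl)-4-methoxybenzenediazonium bromide | CC(=O)c1cc(OC)cc(-c2ccc(OC)c(OC)c2)c1[N+]#N.[Br-]
F7 | step 5 | 2-chloro-8-(3,4-dimethoxyphenyl)-6-methoxynaphthalene-1,4-dione | ClC1=CC(=O)c2cc(OC)cc(-c3ccc(OC)c(OC)c3)c2C1=O
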